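## Structural features

The target is a flavanone: benzo ring A is fused through C4a and C8a to the dihydropyranone ring C (O1, C2, C3, C4=O), and a 4-hydroxy-3-methoxyphenyl ring B is attached to C2 by the C2–C1' bond. Ring A is of the phloroglucinol type with oxygen at C5, C7 and C8a; a 3-methylbut-2-enyl (prenyl) chain sits on C6 between the C5 and C7 hydroxyls, and C8 is unsubstituted. C2 is the only stereocentre (S; O1 > C1' > C3 > H) and has no stereogenic neighbour. It is benzylic and β to the C4 ketone with O1 as a phenoxide leaving group, so base opens ring C to the chalcone and erases it. The prenyl alkene is electron-rich and flanked by two phenols: acid cyclises it to a dimethylchroman and hydrogenation saturates it, so neither acidic deprotection nor hydrogenolysis is safe once it is in place. The real difficulty is regiochemical, because C6 and C8 are each activated by two flanking oxygens and respond alike to small electrophiles, while the phenol oxygens and C5' of ring B compete as well. The key step uses the nucleophilic C6–H of ring A in the unprotected flavanone: a protein pocket that holds the C4=O/5-OH edge and the 7-OH can present C6, and not C8, to C1 of an enzyme-bound dimethylallyl cation.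

## Logic of the disconnections

**10 to 7 and 9.** The C6–C1'' bond is cut. It is the one bond whose formation needs no other change in the molecule, so the product of the forward step is the target itself. The gain is that 7 carries no alkene and can be assembled with hydrogenolysable protecting groups, and that the C6/C8 question is left to a catalyst that can answer it. The forward step must choose C6 over C8, over C5' of ring B, over the phenol oxygens and over attack through C3 of the allyl unit, and it must run near neutral pH so that ring C does not open.

**9 to 8.** The allylic C1–O bond of the diphosphate ester is cut. A primary allylic halide is displaced cleanly by diphosphate, and 8 is a purchasable C5 unit, so one step suffices. The forward step must keep the product away from acid, since the allylic diphosphate ionises easily, and must exchange the lipophilic counter-ions for ammonium so that 9 dissolves in buffer.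

**7 to 6.** Three benzyl C–O bonds are cut. The phenols must be masked for the organometallic step and for the ring closure to 4. Benzyl ethers are chosen over acetal-type ethers because they survive the acid used to close the chromone ring and are removed under neutral conditions. This option exists only because the prenyl group is introduced last. The forward step must stop before the benzylic C2–O1 bond is hydrogenolysed.

**6 to 4 and 5.** The C2–C1' bond is cut. This creates the only stereocentre by catalyst-controlled face selection on a flat acceptor and joins two achiral pieces, one of them purchasable. The acceptor is electron-rich and the product is a ketone that can undergo 1,2-addition or base-induced ring opening. The forward step therefore needs an active, base-free catalyst, and the 4'-oxygen of 5 is protected to avoid phenoxide binding to the metal and to limit protodeboronation.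

**4 to 2, through 3.** The O1–C2 and C2–C3 bonds are cut; C2 comes from a one-carbon amide acetal. This is the standard chromone annulation of an ortho-hydroxy aryl methyl ketone. It requires exactly one free ortho hydroxyl and protecting groups that tolerate the acid-promoted closure.

**2 to 1.** Two benzyl C–O bonds are cut. The symmetrical triphenol 1 is differentiated only by the hydrogen bond of an ortho hydroxyl to the acetyl group. The forward step must stop at the bis-ether and keep C-alkylation of the electron-rich ring low.

## Other disconnections considered

**Alternative 1:** The cut is O1–C8a of ring C. In the forward direction the (S)-carbinol of the bromo alcohol A2 would displace bromide at C8a under Pd(OAc)2, a bulky biarylphosphine and Cs2CO3, closing ring C to the protected flavan-4-ol A1.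
- In its favour: the prenyl group is placed on ring A before ring C exists, so the C6/C8 question never arises. C2 is made as a carbinol by reliable carbonyl chemistry and is carried with retention, because the coupling forms the bond at oxygen. C4 is at the alcohol level, so no base-labile β-aryloxy ketone is present during the basic step.
- Against it: A1 is still three operations from 10 (desilylation, oxidation at C4, removal of three MOM groups), and the C4 stereocentre is built only to be destroyed. Oxidative addition of zerovalent palladium into an electron-rich aryl bromide is slow, and β-hydride elimination from the palladium alkoxide of a secondary benzylic alcohol is a known competing path. The closing acid treatment would meet a prenyl group between two freshly liberated phenols, which invites chroman formation and may erode C2.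
- Comparison: on structure the alternative is the better of the two in one respect, since regiochemistry is fixed by construction and does not depend on a protein. On mechanism it is at least the equal in predictability of the bond-forming event. On step economy it is clearly worse, probably more than twice the six steps of the chosen plan, and it ends in acid, which the chosen plan avoids.

**Alternative 2:** The cut is C4a–C5 of ring A. In the forward direction Mg(OMe)2 would convert the β-keto ester A4 into a chelated polyenolate, C4a would attack the ester carbonyl, and enolisation would aromatise ring A to give A3.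
- In its favour: ring A and its whole substitution pattern arise in one event, with the prenyl group locked at C6 by its place in the chain between C5 and C7. The two ring A hydroxyls emerge free, so only one MOM group remains to be removed. The step mirrors polyketide folding.
- Against it: A4 is a sensitive polycarbonyl compound with several acidic sites, and its enantioselective preparation would be long. O-acylation and aldol pathways compete with the C-acylation. The C2 centre lies β to a carbonyl with an oxygen leaving group, so basic chelating conditions threaten it by ring opening and reclosure, more so once O1 becomes a phenoxide. The final acid step again meets a prenyl group next to free phenols.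
- Comparison: on structure the alternative is better at fixing the prenyl position without a selective catalyst, and nearly equal in protecting-group load at the end (one group against none). On mechanism the chosen plan is safer, since its last step is neutral and aqueous while this one exposes C2 to base. On step economy the alternative is worse.

**Alternative 3:** The cut is C2–C1'. In the forward direction the prenylated chromone A6 and the boronic acid A7 would combine under a monovalent rhodium catalyst with a chiral bicyclic diene to give the tris-MOM flavanone A5. Such a catalyst is better generated from [RhCl(C2H4)2]2, the diene and aqueous KOH than from [Rh(OH)(cod)]2, because cod is not readily displaced by a chiral diene.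
- In its favour: the stereo-defining reaction is the same as step 3 of the chosen route, so in how C2 is set the two plans are equal. No protein is needed and every step runs in ordinary glassware; in accessibility and ease of scale-up the alternative is the better.
- Against it: the regiochemical problem is moved, not removed. A6 would have to come from the prenylated ketone A8, whose two ortho hydroxyls must be told apart. The hydroxyl flanked by the prenyl group is the more hindered and the likelier to stay unprotected, and ring closure through it would put the prenyl group at C8; enforcing the other course costs steps. The 5-MOM ether, squeezed between the prenyl group and C4=O, adds hindrance near the acceptor. Acidic removal of three MOM groups with the prenyl group in place risks chroman formation, hydration of the alkene and erosion of C2.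
- Comparison: on structure the plans are equal for C2 and differ in where the C6/C8 decision is taken. On mechanism the alternative is the equal or better in predictability, since it does not depend on an enzyme accepting the substrate. On step economy it is somewhat longer (an estimated eight to ten steps) and needs an acidic end-game that the chosen plan does not.

Key step: step 6

Assumption: 5, 8 and tris(tetrabutylammonium) hydrogen diphosphate are taken as catalogue chemicals, which removes an aryl borylation and an alcohol-to-halide step.
Assumption: the prenyltransferase of step 6 is used as a purified recombinant protein from heterologous expression; its preparation is a biochemical operation and is not counted as a synthetic step.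
Assumption: the sense of induction of the diphosphine in step 3 (MeO-F12-BIPHEP, 6,6'-dimethoxy-2,2'-bis[bis(3,4,5-trifluorophenyl)phosphino]-1,1'-biphenyl) is fixed beforehand on a model chromone, and the antipode that leads to the (2S) product is used.
Remark: a check of the structures shows C2 as S and ring B as 4'-hydroxy-3'-methoxy in 7 and 10, with the prenyl group at C6; no structural correction is needed. The changes made concern the protecting groups (benzyl in place of acetal ethers) and the starting materials.

## Steps

Step 1
Reactants: 1 2,4,6-trihydroxyacetophenone (phloroacetophenone)
Product: 2 1-[2,4-bis(benzyloxy)-6-hydroxyphenyl]ethan-1-one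
Conditions: BnBr (2.1 equiv), K2CO3 (2.2 equiv), DMF, 0 °C to rt
Reagents that add atoms: benzyl bromide, BrCc1ccccc1
Why: Williamson ether synthesis; the 4-hydroxyl and one ortho hydroxyl react, while the remaining ortho hydroxyl is held in a hydrogen bond to the acetyl carbonyl and is much less nucleophilic, so alkylation should stop at the bis-ether with a slight excess of halide.

Step 2
Reactants: 2 1-[2,4-bis(benzyloxy)-6-hydroxyphenyl]ethan-1-one
Product: 4 5,7-bis(benzyloxy)-4H-chromen-4-one, via enaminone 3 (not isolated)
Conditions: Me2NCH(OMe)2 (2 equiv), toluene, 95 °C; evaporate; conc. HCl, CH2Cl2, rt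
Reagents that add atoms: N,N-dimethylformamide dimethyl acetal, COC(OC)N(C)C
Why: Condensation of the methyl ketone with the amide acetal gives enaminone 3, and acid then promotes conjugate addition of the free ortho hydroxyl and loss of dimethylamine (enaminone route to chromones); benzyl ethers tolerate the brief HCl treatment that acetal ethers would not.

Step 3
Reactants: 4 5,7-bis(benzyloxy)-4H-chromen-4-one; 5 [4-(benzyloxy)-3-methoxyphenyl]boronic acid
Product: 6 (2S)-5,7-bis(benzyloxy)-2-[4-(benzyloxy)-3-methoxyphenyl]-2,3-dihydro-4H-chromen-4-one
Conditions: 5 (2.5 equiv, in portions), [Rh(OH)(cod)]2 (2.5 mol%), MeO-F12-BIPHEP (5.5 mol%), CH2Cl2/H2O, 20 °C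
Reagents that add atoms: none
Why: Hayashi–Miyaura-type asymmetric 1,4-addition: transmetalation of 5 to the hydroxorhodium–diphosphine complex, insertion of the C2=C3 bond of 4 into the Rh–aryl bond and protonolysis of the rhodium enolate by water. The C2 stereocentre is set by the chiral diphosphine, which exposes one face of the planar chromone; the electron-poor ligand should speed insertion into the electron-rich acceptor, and the base-free medium avoids ring opening of the product.

Step 4
Reactants: 6 (2S)-5,7-bis(benzyloxy)-2-[4-(benzyloxy)-3-methoxyphenyl]-2,3-dihydro-4H-chromen-4-one
Product: 7 (2S)-homoeriodictyol, (2S)-5,7-dihydroxy-2-(4-hydroxy-3-methoxyphenyl)-2,3-dihydro-4H-chromen-4-one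
Conditions: H2 (1 atm), 10% Pd/C, EtOAc/MeOH, rt
Reagents that add atoms: none
Why: Palladium-catalysed hydrogenolysis of three aryl benzyl ethers under neutral conditions, which involve no enolisation and should leave C2 untouched; the step is admissible only because no alkene is present yet, and it is stopped at full conversion so that the benzylic C2–O1 bond is not cleaved.

Step 5
Reactants: 8 1-bromo-3-methylbut-2-ene (prenyl bromide)
Product: 9 dimethylallyl diphosphate (drawn as the free acid, handled as its triammonium salt)
Conditions: (n-Bu4N)3HP2O7 (2 equiv), MeCN, rt; then cation exchange (Dowex 50WX8, ammonium form), cellulose chromatography, lyophilisation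
Reagents that add atoms: tris(tetrabutylammonium) hydrogen diphosphate, CCCC[N+](CCCC)(CCCC)CCCC.CCCC[N+](CCCC)(CCCC)CCCC.CCCC[N+](CCCC)(CCCC)CCCC.OP(=O)([O-])OP(=O)([O-])[O-]
Why: SN2 displacement of the primary allylic bromide by the diphosphate anion, which the tetrabutylammonium counter-ions make soluble and nucleophilic in acetonitrile (standard allylic diphosphorylation); exchange to the ammonium salt should give a water-soluble form fit for the enzyme, and working above pH 7 prevents ionisation of the allylic C–O bond.

Step 6
Reactants: 7 (2S)-homoeriodictyol; 9 dimethylallyl diphosphate
Product: 10 (2S)-5,7-dihydroxy-2-(4-hydroxy-3-methoxyphenyl)-6-(3-methylbut-2-en-1-yl)-2,3-dihydro-4H-chromen-4-one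
Conditions: recombinant 7-DMATS (Aspergillus fumigatus), 9 (2 equiv), Tris-HCl 50 mM pH 7.5, CaCl2 5 mM, DMSO 5% v/v, 37 °C, 16 h; EtOAc extraction, reversed-phase chromatography
Reagents that add atoms: none
Why: Aromatic prenyltransferase-catalysed Friedel–Crafts alkylation: the enzyme binds 9, ionises its C–O bond to a dimethylallyl cation/diphosphate ion pair held by cation–π contacts in its aromatic-lined barrel, and C6 of ring A of 7 attacks C1 of the cation to give an arenium ion that loses the C6 proton and rearomatises. The closest known reaction type is the regiospecific C6 prenylation of 5,7-dihydroxyflavanones with dimethylallyl diphosphate by fungal dimethylallyltryptophan synthase-type enzymes. No ring is closed and no stereocentre is made; C2 should stay S because the medium is aqueous buffer near neutral pH and the step involves no enolisation. The selectivity needed is C6 over C8, over C5' of ring B, over the phenol oxygens and over attack through C3 of the cation (reverse prenylation). It is secured by the fixed orientation of the flavanone relative to the bound cation, with the hydrogen-bonded 5-OH/C4=O edge and the 7-OH as recognition elements that place C6, and not C8, within bonding distance of C1 of the cation. A second alkylation is disfavoured because the product is bulkier, and the excess of 9 compensates for its background hydrolysis.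

## Compound list

1 | 2,4,6-trihydroxyacetophenone (phloroacetophenone) | CC(=O)c1c(O)cc(O)cc1O | starting material
2 | 1-[2,4-bis(benzyloxy)-6-hydroxyphenyl]ethan-1-one | CC(=O)c1c(O)cc(OCc2ccccc2)cc1OCc1ccccc1 | intermediate
3 | (E)-1-[2,4-bis(benzyloxy)-6-hydroxyphenyl]-3-(dimethylamino)prop-2-en-1-one | CN(C)/C=C/C(=O)c1c(O)cc(OCc2ccccc2)cc1OCc1ccccc1 | intermediate (not isolated)
4 | 5,7-bis(benzyloxy)-4H-chromen-4-one | O=c1ccoc2cc(OCc3ccccc3)cc(OCc3ccccc3)c12 | intermediate
5 | [4-(benzyloxy)-3-methoxyphenyl]boronic acid | COc1cc(B(O)O)ccc1OCc1ccccc1 | starting material
6 | (2S)-5,7-bis(benzyloxy)-2-[4-(benzyloxy)-3-methoxyphenyl]-2,3-dihydro-4H-chromen-4-one | COc1cc([C@@H]2CC(=O)c3c(OCc4ccccc4)cc(OCc4ccccc4)cc3O2)ccc1OCc1ccccc1 | intermediate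
7 | (2S)-homoeriodictyol, (2S)-5,7-dihydroxy-2-(4-hydroxy-3-methoxyphenyl)-2,3-dihydro-4H-chromen-4-one | COc1cc([C@@H]2CC(=O)c3c(O)cc(O)cc3O2)ccc1O | intermediate
8 | 1-bromo-3-methylbut-2-ene (prenyl bromide) | CC(C)=CCBr | starting material
9 | dimethylallyl diphosphate (free acid drawn; handled as the triammonium salt) | CC(C)=CCOP(=O)(O)OP(=O)(O)O | intermediate
10 | (2S)-5,7-dihydroxy-2-(4-hydroxy-3-methoxyphenyl)-6-(3-methylbut-2-en-1-yl)-2,3-dihydro-4H-chromen-4-one | COc1cc([C@@H]2CC(=O)c3c(cc(O)c(CC=C(C)C)c3O)O2)ccc1O | target

## Step count and least certain steps

Total step count: 6. Longest linear sequence: 5 steps (steps 1, 2, 3, 4 and 6); step 5 is a one-step side branch.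

**Step 6 (key step).**
- What may go wrong: turnover may be too low because the 3'-methoxy-4'-hydroxy ring B fits the pocket poorly. Part of the prenyl transfer may go to C8, to ring B or to oxygen. The C2 configuration may erode slowly by reversible ring opening during a long incubation. Hydrolysis of 9 may outrun transfer.
- Fallback, from 7 back to 10: a chemical C6 prenylation in which the position is fixed by an ortho-Claisen rearrangement from O5, whose only free ortho carbon is C6.
  - Acetylation of the two non-chelated hydroxyls of 7 (Ac2O, pyridine, 0 °C) would give (2S)-7,4'-di-O-acetylhomoeriodictyol F3.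
  - Mitsunobu etherification of the chelated 5-hydroxyl with allyl alcohol (PPh3, DIAD, THF) would give (2S)-5-O-allyl-7,4'-di-O-acetylhomoeriodictyol F4.
  - Claisen rearrangement catalysed by Eu(fod)3 (CHCl3, 60 °C) would move the allyl group to C6 and give (2S)-6-allyl-7,4'-di-O-acetylhomoeriodictyol F5.
  - Cross-metathesis with excess 2-methylbut-2-ene and the second-generation Grubbs catalyst RuCl2(=CHPh)(H2IMes)(PCy3) would turn allyl into prenyl and give the (2S)-7,4'-di-O-acetyl derivative of the target, F6.
  - Near-neutral deacetylation (NH4OAc, aqueous MeOH, rt) would return 10.
  - An allyl ether is used and not a prenyl ether because a prenyl ether would give the reverse-prenyl dienone, which relays by a Cope shift to C8.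

**Step 3.**
- What may go wrong: insertion into the electron-rich, peri-substituted acceptor may be slow, so that protodeboronation of the electron-rich boronic acid outruns addition. Aryl transfer to the C4 ketone of the product may occur. Facial discrimination may be insufficient.
- Fallback, from 2 back to 6: Claisen–Schmidt condensation of 2 with purchased 4-(benzyloxy)-3-methoxybenzaldehyde (KOH, EtOH) would give the chalcone (E)-1-[2,4-bis(benzyloxy)-6-hydroxyphenyl]-3-[4-(benzyloxy)-3-methoxyphenyl]prop-2-en-1-one F1. Oxa-Michael ring closure (NaOAc, EtOH, reflux) would give the racemic flavanone rac-5,7-bis(benzyloxy)-2-[4-(benzyloxy)-3-methoxyphenyl]-2,3-dihydro-4H-chromen-4-one F2. Preparative chromatography on a polysaccharide chiral stationary phase would deliver 6, and the unwanted antipode could be recycled through base-mediated ring opening.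

**Step 4.**
- What may go wrong: over-reduction by hydrogenolysis of the benzylic C2–O1 bond with opening of ring C, or incomplete cleavage of the hindered 5-O-benzyl ether.
- Fallback, from 6 back to 7: non-reductive Lewis-acid debenzylation with BCl3 and pentamethylbenzene as benzyl-cation scavenger in CH2Cl2 at −78 °C, a temperature at which the 3'-methyl ether should persist. No new compound arises on the way (F0).

## Further compounds

F1 | step 3 | (E)-1-[2,4-bis(benzyloxy)-6-hydroxyphenyl]-3-[4-(benzyloxy)-3-methoxyphenyl]prop-2-en-1-one | COc1cc(/C=C/C(=O)c2c(O)cc(OCc3ccccc3)cc2OCc2ccccc2)ccc1OCc1ccccc1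
F2 | step 3 | rac-5,7-bis(benzyloxy)-2-[4-(benzyloxy)-3-methoxyphenyl]-2,3-dihydro-4H-chromen-4-one | COc1cc(C2CC(=O)c3c(OCc4ccccc4)cc(OCc4ccccc4)cc3O2)ccc1OCc1ccccc1
F0 | step 4 | none | none
F3 | step 6 | (2S)-7,4'-di-O-acetylhomoeriodictyol | COc1cc([C@@H]2CC(=O)c3c(O)cc(OC(C)=O)cc3O2)ccc1OC(C)=O
F4 | step 6 | (2S)-5-O-allyl-7,4'-di-O-acetylhomoeriodictyol | COc1cc([C@@H]2CC(=O)c3c(OCC=C)cc(OC(C)=O)cc3O2)ccc1OC(C)=O
F5 | step 6 | (2S)-6-allyl-7,4'-di-O-acetylhomoeriodictyol | COc1cc([C@@H]2CC(=O)c3c(cc(OC(C)=O)c(CC=C)c3O)O2)ccc1OC(C)=O
F6 | step 6 | (2S)-7,4'-di-O-acetyl derivative of the target | COc1cc([C@@H]2CC(=O)c3c(cc(OC(C)=O)c(CC=C(C)C)c3O)O2)ccc1OC(C)=O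
A1 | alternative 1 | (2S,4R)-4-(tert-butyldimethylsilyloxy)-5,7-bis(methoxymethoxy)-2-[3-methoxy-4-(methoxymethoxy)phenyl]-6-(3-methylbut-2-en-1-yl)chromane | COc1cc([C@@H]2C[C@@H](O[Si](C)(C)C(C)(C)C)c3c(cc(OCOC)c(CC=C(C)C)c3OCOC)O2)ccc1OCOC
A2 | alternative 1 | (1S,3R)-3-[6-bromo-2,4-bis(methoxymethoxy)-3-(3-methylbut-2-en-1-yl)phenyl]-3-(tert-butyldimethylsilyloxy)-1-[3-methoxy-4-(methoxymethoxy)phenyl]propan-1-ol | COc1cc([C@@H](O)C[C@@H](O[Si](C)(C)C(C)(C)C)c2c(Br)cc(OCOC)c(CC=C(C)C)c2OCOC)ccc1OCOC
A3 | alternative 2 | (2S)-5,7-dihydroxy-2-[3-methoxy-4-(methoxymethoxy)phenyl]-6-(3-methylbut-2-en-1-yl)-2,3-dihydro-4H-chromen-4-one | COc1cc([C@@H]2CC(=O)c3c(cc(O)c(CC=C(C)C)c3O)O2)ccc1OCOC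
A4 | alternative 2 | methyl 4-{(2S)-2-[3-methoxy-4-(methoxymethoxy)phenyl]-4-oxo-3,4-dihydro-2H-pyran-6-yl}-2-(3-methylbut-2-en-1-yl)-3-oxobutanoate | COC(=O)C(CC=C(C)C)C(=O)CC1=CC(=O)C[C@@H](c2ccc(OCOC)c(OC)c2)O1
A5 | alternative 3 | (2S)-5,7-bis(methoxymethoxy)-2-[3-methoxy-4-(methoxymethoxy)phenyl]-6-(3-methylbut-2-en-1-yl)-2,3-dihydro-4H-chromen-4-one | COc1cc([C@@H]2CC(=O)c3c(cc(OCOC)c(CC=C(C)C)c3OCOC)O2)ccc1OCOC
A6 | alternative 3 | 5,7-bis(methoxymethoxy)-6-(3-methylbut-2-en-1-yl)-4H-chromen-4-one | O=c1ccoc2cc(OCOC)c(CC=C(C)C)c(OCOC)c12
A7 | alternative 3 | [3-methoxy-4-(methoxymethoxy)phenyl]boronic acid | COCOc1ccc(B(O)O)cc1OC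
A8 | alternative 3 | 1-[2,4,6-trihydroxy-3-(3-methylbut-2-en-1-yl)phenyl]ethan-1-one | CC(=O)c1c(O)cc(O)c(CC=C(C)C)c1O
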